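**Retrosynthetic overview**

- Feature: the target is one 27-membered ring (C1–C26 plus the ring oxygen). Its C2–C26 polymethylene chain has no substituent, stereocentre or second functional group, so the 26 ring carbons can be cut 16 + 10.
- Key disconnection at C7–C8 and C17–C18: C1–C7 and C18–C26 with the ring oxygen are the 17-membered macrolide ambrettolide 1; C8–C17 are the ten-membered carbocycle cis-cyclodecene 2.
- Forward, a ruthenium alkylidene opens both purchased rings and closes the single 27-membered ring of dienolide 3 in one operation, forming C7=C8 and C17=C18. No other ring is formed at any stage.
- Hydrogenation of both olefins of 3 gives the target 4. Both steps are additions in which no atom of 1, 2 or 3 is lost.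

Key step: step 1

Assumption (chemistry): 1 is taken as the pure (Z)-Δ7 isomer. If a commercial lot contains positional or geometric olefin isomers of the C16 macrolide, the route is unaffected, because every such isomer gives the same saturated lactone 4 after C10 insertion and hydrogenation.

**Route**

Step 1
Reactants: 1 ambrettolide, (Z)-hexadec-7-en-16-olide; 2 cis-cyclodecene
Product: 3 hexacosa-7,17-dien-26-olide (E/Z mixture at both olefins)
Conditions: RuCl2(=CHPh)(PCy3)(H2IMes) (second-generation Grubbs catalyst, H2IMes = 1,3-dimesityl-4,5-dihydroimidazol-2-ylidene; 0.5 mol% on total olefin, two portions), 1,4-benzoquinone (5 mol%), degassed CH2Cl2, 40 °C, Ar; 1 (10 equiv, 10 mM), 2 added by syringe pump over 8 h (final 1 mM); then ethyl vinyl ether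
Reagents that add atoms: none
Why: Proposed new method: the ruthenium alkylidene adds [2+2] to the strained cis olefin of 2 and cycloreversion of the ruthenacyclobutane opens the ten-membered ring, the new chain-end alkylidene opens the unhindered cis C7=C8 olefin of 1 in the same way (the order of the two openings is immaterial), and the resulting open-chain alkylidene, which carries one C16 and one C10 unit, back-bites on its remote chain-end olefin to expel 3 and regenerate the initiating alkylidene. The closest known reaction types are ring-expansion metathesis of a cycloalkene with an acyclic diene (ring-opening followed by ring-closing metathesis), the metathetic cyclodimerisation of simple cycloalkenes to macrocyclic dienes, and the ring–chain equilibration of macrocyclic olefins at high dilution; splicing one cycloalkene into the olefin of a macrolide to give a single larger macrolide is not an established reaction. The only ring closed is the 27-membered lactone (C1–C26 plus O), by ring-closing metathesis of the chain-end alkylidene onto the far chain-end olefin through a ruthenacyclobutane, so that either C7=C8 or C17=C18 is the bond made last. No stereocentre is formed, and the E/Z geometry of the two new olefins is left uncontrolled because step 2 removes it. The step needs single insertion of one C10 unit in competition with the cyclic dimer of 2, the 34-membered diolide from two molecules of 1 and 2:1 adducts: the strain of 2 makes its opening practically irreversible, its low stationary concentration together with the tenfold excess of 1 makes a lactone olefin the likeliest next partner of a C10-terminated alkylidene, and working below the critical concentration of the ring–chain equilibrium keeps the products cyclic. Benzoquinone intercepts ruthenium hydrides, so that olefin migration, which would lead through further metathesis to ring homologues with one CH2 more or fewer, is held back.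

Step 2
Reactants: 3 hexacosa-7,17-dien-26-olide (E/Z mixture)
Product: 4 26-hexacosanolide
Conditions: H2 (1 atm), Pd/C (10 wt%), EtOAc, rt
Reagents that add atoms: none
Why: Heterogeneous catalytic hydrogenation of two unhindered 1,2-disubstituted olefins; the lactone is inert to H2 over Pd/C at ambient pressure, all positional and geometric olefin isomers converge on the one saturated 27-membered lactone, and no stereocentre is present.

**Compound list**

1 | ambrettolide, (Z)-hexadec-7-en-16-olide [(8Z)-oxacycloheptadec-8-en-2-one] | O=C1CCCCC/C=C\CCCCCCCCO1 | starting material
2 | cis-cyclodecene [(Z)-cyclodecene] | C1CCCC/C=C\CCC1 | starting material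
3 | hexacosa-7,17-dien-26-olide (oxacycloheptacosa-8,18-dien-2-one), E/Z mixture at both olefins | O=C1CCCCCC=CCCCCCCCCC=CCCCCCCCCO1 | intermediate
4 | 26-hexacosanolide (oxacycloheptacosan-2-one) | O=C1CCCCCCCCCCCCCCCCCCCCCCCCCO1 | target

**Step count**

Total steps: 2. Longest linear sequence: 2.

**Steps most likely to fail**

The route has only two steps, so both are ranked.

1. Step 1 (proposed new method). Three processes may defeat it:
- The C10 unit may be distributed over several ring sizes. The by-products would be the cyclic dimer of 2, the 2:1 adduct and the diolide from two molecules of 1.
- Initiation on internal olefins may be slow, and the catalyst may decay at high dilution.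
- Olefin migration followed by metathesis may give ring homologues that could no longer be separated after hydrogenation.

The hydrocarbon dimer (no ester) and the diolides (two esters) should separate from the mono-lactone 3 on silica. Excess 1 should be recoverable by bulb-to-bulb distillation. The 2:1 adduct would need size-exclusion chromatography.

Fallback (known chemistry, sets out from 1, returns at 4):
- Partial reduction of 1 with i-Bu2AlH (CH2Cl2, −78 °C) should give (Z)-16-hydroxyhexadec-7-enal F1.
- Separately, 10-bromodecanoic acid and PPh3 in refluxing MeCN should give (9-carboxynonyl)triphenylphosphonium bromide F2.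
- F2 with NaN(SiMe3)2 in THF is converted into the ylide sodium 10-(triphenyl-λ5-phosphanylidene)decanoate F3.
- Wittig olefination of F1 with excess F3 (THF, −78 °C to rt, acidic work-up) should give the seco acid (10Z,17Z)-26-hydroxyhexacosa-10,17-dienoic acid F4.
- Yamaguchi macrolactonisation follows: 2,4,6-trichlorobenzoyl chloride and Et3N in THF form the mixed anhydride (10Z,17Z)-26-hydroxyhexacosa-10,17-dienoic 2,4,6-trichlorobenzoic anhydride F5, which is added slowly to DMAP in toluene at 80 °C (about 1 mM). This should close the 27-membered ring to (10Z,17Z)-hexacosa-10,17-dien-26-olide F6.
- Hydrogenation of F6 under the conditions of step 2 gives 4.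

2. Step 2. Hydrogen uptake may stall through poisoning of the palladium surface by ruthenium, phosphine or quinone residues carried over from step 1, or through poor solubility of the waxy macrocycle.

Fallback (sets out from 3, returns at 4): metal-free reduction with diimide F7, generated in situ from p-toluenesulfonyl hydrazide and NaOAc in refluxing 1,2-dimethoxyethane/water and used in excess, should saturate both olefins without touching the lactone.

**Further compounds**

F1 | step 1 | (Z)-16-hydroxyhexadec-7-enal | O=CCCCCC/C=C\CCCCCCCCO
F2 | step 1 | (9-carboxynonyl)triphenylphosphonium bromide | OC(=O)CCCCCCCCC[P+](c1ccccc1)(c1ccccc1)c1ccccc1.[Br-]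
F3 | step 1 | sodium 10-(triphenyl-λ5-phosphanylidene)decanoate | [Na+].[O-]C(=O)CCCCCCCCC=P(c1ccccc1)(c1ccccc1)c1ccccc1
F4 | step 1 | (10Z,17Z)-26-hydroxyhexacosa-10,17-dienoic acid | OC(=O)CCCCCCCC/C=C\CCCCC/C=C\CCCCCCCCO
F5 | step 1 | (10Z,17Z)-26-hydroxyhexacosa-10,17-dienoic 2,4,6-trichlorobenzoic anhydride | OCCCCCCCC/C=C\CCCCC/C=C\CCCCCCCCC(=O)OC(=O)c1c(Cl)cc(Cl)cc1Cl
F6 | step 1 | (10Z,17Z)-hexacosa-10,17-dien-26-olide | O=C1CCCCCCCC/C=C\CCCCC/C=C\CCCCCCCCO1
F7 | step 2 | diimide (diazene) | N=N
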